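(Readings and results were computed with constants of no real substance; scatter was added.)

By 3.00 min both earlier runs have gone flat, with X still at 83.4% in alder and 79.1% in oak at 10.0 min, and the plateau climbs with the charge of G.

| setting | alder | oak | flask |
|---|---|---|---|
| X | 0.34 M | 0.34 M | 0.34 M |
| G | 0.10 M | 0.15 M | 0.204 M |
| remark | run made earlier | run made earlier |  |
| time |  |  | 10 min |

| run | time / min | X / % | Z / % |
|---|---|---|---|
| alder | 0.833 | 85.1 | 14.7 |
| alder | 1.33 | 84.9 | 15.4 |
| alder | 2.00 | 83.6 | 16.8 |
| alder | 3.00 | 83.4 | 17.1 |
| alder | 4.00 | 82.9 | 17.6 |
| alder | 6.00 | 83.2 | 17.5 |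
| alder | 10.0 | 83.4 | 16.2 |
| oak | 0.500 | 82.7 | 17.3 |
| oak | 1.50 | 79.4 | 20.0 |
| oak | 3.00 | 78.6 | 21.3 |
| oak | 4.00 | 79.3 | 20.9 |
| oak | 6.00 | 79.3 | 20.9 |
| oak | 8.00 | 79.7 | 21.5 |
| oak | 10.0 | 79.1 | 21.8 |

(scatter of a reading: 0.5 percentage points)

- which holds at 10 min: what has brought the reaction to rest, or that it has not come to rest (it is still moving / forward and back rates have come level / all of X has reacted / G has run out first)
- how much of the X has reacted by 10 min
- how much Z there is at 10 min, in percent of the X charged
- amount of Z if the flask were left three thousand times as long, in percent of the X charged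

- candidate steps: 2 G -> E; X + G -> Z
- the reaction counts as stopped when no species that holds the X changes by six tenths of a point or more over the second half of the time

Taking the plateau as the mean of Z and of X lost over the flat readings gives 16.9% in alder and 21.0% in oak. Both candidate steps run one way, so this reckoning treats the plateau as the end of G, the limiting reagent.

There are two ways to carry this to the flask. The first holds Z per G constant at its oak value, which gives 14.0% for alder and 28.6% for the flask.

The second gives G two exits. X + G → Z spends one G per X at a rate in [X][G], and the pairing to E spends G at a rate in [G] squared. Per X consumed, G falls by 1 + m[G]/[X], where m is the selectivity factor, the ratio of the G-loss constants of the pairing and of the step to Z. Integrated to the end of G, this gives (1/r)^n = 1 + n·g, with r the fraction of X left, g the G charged per X charged, and n = m − 1. Oak's plateau gives n = 4.84, the competition number. It reckons 16.7% for alder and 24.5% for the flask.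

The two ways part, and alder, read at 16.9%, exposes the first: Z per G is larger in alder than in oak, so that yield is not constant.

The forecast says G has run out first, with conversion 25%, Z 25% and 25% on long standing, on the ground that “G being consumed by 2 G → E fits better”. The reckoning here, from n, stands at 24.5% against the forecast's 25%.

    2 G → E (k = 0.361 L mol⁻¹ s⁻¹)
    X + G → Z (k = 0.125 L mol⁻¹ s⁻¹)

In the flask G has run out first: at 10.0 min G stands at 0% of its charge and X at 75%, with conversion 24.7%, Z 24.7%, and 24.7% on long standing. Against this, n reckoned 24.5%; for 0.35 M of G it reckons 30.9%, and that neighbour flask holds 31.1%. At the start of the flask, G goes to Z more slowly than to E, at 0.29 of that rate. At 0.154 min the flask's ratio is still below one, at 0.78.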